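**Assumptions (one line):** The methine stereocentre differs between its two aryl groups only by a remote OMe versus OH, so I assume it is configurationally stable under the neutral or mildly basic conditions used. I also assume the Felkin–Anh relay in Step 6 gives a separable diastereomer mixture, with the desired isomer in the majority.

## Retrosynthetic overview
1. Target 15 comes from late C-prenylation of the only free ring position (ring A C5) of diarylmethane 14.
2. 14 comes from radical removal of the relay oxygen on the carbon next to the methine in 13. That carbon is the valine-derived stereocentre and becomes the CH2 of the isobutyl group.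
3. 13 forms in the key step: photodehydration of benzylic alcohol 11 gives an o-quinone methide, and ring A phenol 6 traps it as a C-nucleophile. The new methine stereocentre is set by the adjacent (S)-silyloxy centre (polar Felkin–Anh).
4. 11 comes from ortho-hydroxyalkylation of 3-prenylphloroacetophenone (3) with aldehyde 10, which is made from (S)-2-hydroxy-3-methylbutanoate.
5. No ring is constructed. Both aromatic rings come from phloroacetophenone and 5-methoxyresorcinol.

## Route

**Step 1**
Reactants: 1 (2,4,6-trihydroxyacetophenone), 2 (prenyl bromide)
Product: 3 (1-(2,4,6-trihydroxy-3-prenylphenyl)ethanone)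
Conditions: KOH (2.2 equiv), H2O, 0 °C to rt, 3 h; chromatography to remove di-C- and O-prenyl products
Reagents that add atoms: prenyl bromide, CC(C)=CCBr
Why: C-alkylation of the phenolate (Friedel–Crafts-type); C3 and C5 of 1 are equivalent, so only one regioisomer is possible.

**Step 2**
Reactants: 4 (5-methoxyresorcinol), 5 (acetic acid)
Product: 6 (1-(2,4-dihydroxy-6-methoxyphenyl)ethanone)
Conditions: BF3·OEt2, 80 °C, 2 h; the major regioisomer (acylation para to one OH) is separated by chromatography
Reagents that add atoms: acetic acid, CC(=O)O
Why: BF3-mediated Friedel–Crafts (Hoesch-type) acylation gives the acetyl group flanked by OH and OMe, as required for ring A.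

**Step 3**
Reactants: 7 (methyl (S)-2-hydroxy-3-methylbutanoate), 8 (TBSCl)
Product: 9 (methyl (S)-2-(TBSO)-3-methylbutanoate)
Conditions: TBSCl (1.2 equiv), imidazole, DMF, rt, 12 h
Reagents that add atoms: TBSCl, CC(C)(C)[Si](C)(C)Cl
Why: Standard silylation; the carbinol stereocentre is untouched and stays (S).

**Step 4**
Reactants: 9
Product: 10 ((S)-2-(TBSO)-3-methylbutanal)
Conditions: DIBAL-H (1.1 equiv), CH2Cl2, –78 °C, 1 h; Rochelle salt work-up; used crude at once
Reagents that add atoms: none
Why: Partial ester reduction at low temperature gives the α-silyloxy aldehyde without epimerisation.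

**Step 5**
Reactants: 3, 10
Product: 11 (benzylic alcohol: ring B–CH(OH)–CH(OTBS)iPr, Cα (S), carbinol carbon as an epimer mixture)
Conditions: 3 with MgBr2·OEt2 (3 equiv) and iPr2NEt (3 equiv), CH2Cl2, 0 °C, 30 min; then 10 (1.5 equiv), 0 °C to rt, 12 h; cold citrate work-up
Reagents that add atoms: none
Why: Casiraghi-type ortho-hydroxyalkylation. The Mg phenoxide–alkoxide chelate stops the adduct from losing water to the o-QM, which prevents over-arylation. The carbinol epimers are irrelevant because that centre becomes planar in Step 6.

**Step 6**
Reactants: 11, 6 (3 equiv)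
Product: 12 (diarylmethane with the free Cα–OTBS; C* (S), Cα (S))
Conditions: MeCN (0.02 M, degassed), 350 nm, 10 °C, 8 h, no additives; chromatography removes the minor diastereomer and any C5-coupled regioisomer
Reagents that add atoms: none
Why: Proposed new method: excited-state intramolecular proton transfer from the free phenol OH of 11 to the benzylic OH releases water and gives ring B's o-quinone methide at low steady-state concentration and neutral pH. Phenol 6 then adds through its C3 carbon, between the two OH groups (1,4-addition/Friedel–Crafts type). The nucleophile attacks anti to the C–OTBS bond and past the α-H rather than the isopropyl group (polar Felkin–Anh), so (S)-Cα gives (S)-C*, which is (R) in the target after deoxygenation. The closest known reactions are photodehydration of 2-hydroxybenzyl alcohols to o-QMs and the thermal Knoevenagel–Michael coupling of acylphloroglucinols.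

**Step 7**
Reactants: 12
Product: 13 (free secondary alcohol at Cα)
Conditions: HF·pyridine (10 equiv), THF/pyridine 4:1, 0 °C to rt, 16 h
Reagents that add atoms: none
Why: Buffered fluoride cleaves the silyl ether (desilylation) and is acid-free enough to keep the prenyl group and the diarylmethane intact; no stereocentre is involved.

**Step 8**
Reactants: 13
Product: 14 (deoxygenated diarylmethane; ring A still lacks prenyl)
Conditions: (i) 3-aryl-benzoxazolium salt (1.5 equiv), pyridine, MeCN, rt, 1 h; (ii) [Ir(dF(CF3)ppy)2(dtbbpy)]PF6 (1 mol %), iPr3SiSH (20 mol %), blue LEDs, rt, 16 h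
Reagents that add atoms: none
Why: NHC-mediated photoredox deoxygenation converts the N,O-acetal of the alcohol into a secondary alkyl radical, which is reduced by hydrogen-atom transfer. The relay stereocentre is destroyed, while C* is not involved. This is known chemistry applied to a new substrate; the neophyl-type aryl shift is outcompeted by fast hydrogen-atom trapping.

**Step 9**
Reactants: 14, 2
Product: 15 (target)
Conditions: prenyl bromide (1.1 equiv), KOH (2.5 equiv), MeOH/H2O, 0 °C to rt, 2 h
Reagents that add atoms: prenyl bromide, CC(C)=CCBr
Why: Ring B has no free carbon, so C-prenylation occurs only at ring A C5 (between OH and OMe), by phenolate C-alkylation in a protic medium. The stereocentre is not touched.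

## Compound list
1 | 2,4,6-trihydroxyacetophenone | CC(=O)c1c(O)cc(O)cc1O | starting material
2 | prenyl bromide | CC(C)=CCBr | starting material
3 | 1-(2,4,6-trihydroxy-3-prenylphenyl)ethanone | CC(=O)c1c(O)c(CC=C(C)C)c(O)cc1O | intermediate
4 | 5-methoxyresorcinol | COc1cc(O)cc(O)c1 | starting material
5 | acetic acid | CC(=O)O | starting material
6 | 1-(2,4-dihydroxy-6-methoxyphenyl)ethanone | COc1cc(O)cc(O)c1C(C)=O | intermediate
7 | methyl (S)-2-hydroxy-3-methylbutanoate | COC(=O)[C@@H](O)C(C)C | starting material
8 | TBSCl | CC(C)(C)[Si](C)(C)Cl | starting material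
9 | methyl (S)-2-(TBSO)-3-methylbutanoate | COC(=O)[C@@H](O[Si](C)(C)C(C)(C)C)C(C)C | intermediate
10 | (S)-2-(TBSO)-3-methylbutanal | O=C[C@@H](O[Si](C)(C)C(C)(C)C)C(C)C | intermediate
11 | benzylic alcohol, Cα (S), carbinol epimeric | CC(=O)c1c(O)c(CC=C(C)C)c(O)c(C(O)[C@@H](O[Si](C)(C)C(C)(C)C)C(C)C)c1O | intermediate
12 | diarylmethane with Cα–OTBS (C* S, Cα S) | COc1cc(O)c([C@H]([C@@H](O[Si](C)(C)C(C)(C)C)C(C)C)c2c(O)c(CC=C(C)C)c(O)c(C(C)=O)c2O)c(O)c1C(C)=O | intermediate
13 | diarylmethane with free Cα–OH | COc1cc(O)c([C@H]([C@@H](O)C(C)C)c2c(O)c(CC=C(C)C)c(O)c(C(C)=O)c2O)c(O)c1C(C)=O | intermediate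
14 | des-prenyl ring A diarylmethane | COc1cc(O)c([C@H](CC(C)C)c2c(O)c(CC=C(C)C)c(O)c(C(C)=O)c2O)c(O)c1C(C)=O | intermediate
15 | CID44559660 (R) | COc1c(CC=C(C)C)c(O)c([C@H](CC(C)C)c2c(O)c(CC=C(C)C)c(O)c(C(C)=O)c2O)c(O)c1C(C)=O | target

**Total steps:** 9. **Longest linear sequence:** 7 (7 → 9 → 10 → 11 → 12 → 13 → 14 → 15).

## Three steps most likely to fail
1. **Step 6 (proposed new photochemical coupling).** Photodehydration may be inefficient, diastereoselectivity may be low, or the product may undergo photochemical retro-Michael scrambling. Fallback: generate the same o-QM thermally from 11 (cat. Et3N, MeCN, 60 °C) and trap it with 6, using the same Felkin–Anh relay.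
2. **Step 8 (deoxygenation on the unprotected polyphenol).** Phenol oxidation, thiyl-radical thiol-ene addition to the prenyl group, C*–H racemisation or a neophyl aryl shift could occur. Fallback: peracetylate 12 (Ac2O, py, DMAP), remove TBS (HF·py), form the phenyl thionocarbonate, reduce with Bu3SnH/AIBN, then deacetylate (K2CO3, MeOH) to give 14.
3. **Step 5 (isolable benzylic alcohol).** The Mg adduct may collapse to the o-QM and give bis-arylation or homodimer. Fallback: BF3-mediated acylation of 3 with (S)-2-acetoxy-3-methylbutanoic acid, then NaBH4 reduction, giving the Cα–OAc analogue of 11 that is carried through Step 6 with mild methanolysis replacing Step 7.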